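**Retrosynthetic overview**

1. Numbering: cyclohexane C1/C10–C14, oxolane C1–C2–O–C9–C10, oxonane O/C2–C9. The plan rests on the seven-membered lactone O–C16(=O)–C15–C14–C1–C2–C3, whose carbonyl C16 is a single carbon lying between C15 and the oxygen on C3.
2. Target ⇐ hydrogenation of the 15-methylene lactone ⇐ Pd/CO stitching of C15–C16 and C16–O from the C15 alkenyl triflate and the free tertiary C3–OH (carbon monoxide becomes C16).
3. Triflate ⇐ C14 acetyl of a Diels–Alder adduct (C10 2-ethoxydiene + methyl vinyl ketone); the C11 enol ether is unmasked only afterwards for MeMgBr/Ac2O.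
4. Diene ⇐ Stille coupling of the C10 enol triflate of an oxa-bridged bicyclic ketone, on which C3 (methyl addition) and C6/C7 (epoxidation, methoxide) are set beforehand.
5. Bicyclic ketone ⇐ Cu-carbenoid oxonium-ylide [2,3] shift of a tetrahydropyranyl diazoketone ⇐ SmI2 cyclisation. Ring order: tetrahydropyran → oxolane and oxonane together → cyclohexane → lactone.

Key step: step 24

Remark: the SMILES is read as 1S,2S,3S,6R,7R,9S,10R,11R,14R,15R in the numbering above, which requires the (S)-carbinol in step 2; diazomethane is used as a separately prepared ethereal solution.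

Step 1
Reactants: 1 methyl 4,4-dimethoxybutanoate; 2 isopropenylmagnesium bromide
Product: 4 6,6-dimethoxy-2-methylhex-1-en-3-one, via Weinreb amide 3 (not isolated)
Conditions: MeNH(OMe)·HCl, i-PrMgCl, THF, −20 °C; then 2, −20 → 0 °C; aq NH4Cl
Reagents that add atoms: N,O-dimethylhydroxylamine hydrochloride, CNOC.Cl (carried in 3 only)
Why: The magnesium amide of N,O-dimethylhydroxylamine converts the ester into Weinreb amide 3 in the flask, and the Weinreb ketone synthesis then stops at the enone because the chelated tetrahedral adduct survives until the quench; no stereocentre is formed and the acetal is inert to Grignard reagents.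

Step 2
Reactants: 4 6,6-dimethoxy-2-methylhex-1-en-3-one
Product: 5 (S)-6,6-dimethoxy-2-methylhex-1-en-3-ol
Conditions: (R)-2-methyl-CBS-oxazaborolidine (10 mol %), BH3·SMe2, THF, −30 °C; MeOH quench
Reagents that add atoms: none
Why: Corey–Bakshi–Shibata reduction in which the α-branched isopropenyl group acts as the large substituent and the n-alkyl chain as the small one, so that the (R)-oxazaborolidine (mirror image of the familiar (S)-catalyst/aryl methyl ketone → (R)-carbinol case) should deliver hydride to the face giving the (S)-carbinol, from which C2 and C9 are later derived.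

Step 3
Reactants: 5 (S)-6,6-dimethoxy-2-methylhex-1-en-3-ol; 6 ethyl propiolate
Product: 7 ethyl (E)-3-{[(3S)-6,6-dimethoxy-2-methylhex-1-en-3-yl]oxy}prop-2-enoate
Conditions: N-methylmorpholine, CH2Cl2, rt
Reagents that add atoms: none
Why: Tertiary-amine-catalysed oxa-Michael addition of the alcohol to the propiolate gives the (E)-β-alkoxyacrylate (vinylogous carbonate) and leaves the carbinol centre and the acetal untouched.

Step 4
Reactants: 7 β-alkoxyacrylate acetal
Product: 8 ethyl (E)-3-{[(3S)-2-methyl-6-oxohex-1-en-3-yl]oxy}prop-2-enoate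
Conditions: TsOH·H2O (cat.), THF/H2O, rt
Reagents that add atoms: water, O
Why: Acid-catalysed acetal hydrolysis frees the aldehyde, while the electron-poor β-alkoxyacrylate is far less acid-labile than an ordinary enol ether and should survive.

Step 5
Reactants: 8 aldehyde β-alkoxyacrylate
Product: 9 ethyl 2-[(2S,3R,6S)-3-hydroxy-6-(prop-1-en-2-yl)oxan-2-yl]acetate
Conditions: SmI2, MeOH, THF, 0 °C
Reagents that add atoms: none
Why: Samarium diiodide ketyl–olefin reductive cyclisation in which the Sm-chelated ketyl adds 6-exo to the acrylate β-carbon through a chair with the isopropenyl group equatorial, which sets C2 cis to the carbinol carbon across the ring oxygen (2,6-cis) and the new hydroxyl trans to the acetate arm (2,3-trans).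

Step 6
Reactants: 9 tetrahydropyranol ester
Product: 10 ethyl 2-[(2S,3R,6S)-3-(tert-butyldimethylsilyloxy)-6-(prop-1-en-2-yl)oxan-2-yl]acetate
Conditions: TBSCl, imidazole, DMF, rt
Reagents that add atoms: tert-butyldimethylsilyl chloride, CC(C)(C)[Si](C)(C)Cl
Why: Standard silylation of the secondary alcohol; the TBS ether prevents O–H insertion of the later carbenoid and is too poor a donor to compete for it.

Step 7
Reactants: 10 silyl ether ester
Product: 11 2-[(2S,3R,6S)-3-(tert-butyldimethylsilyloxy)-6-(prop-1-en-2-yl)oxan-2-yl]acetic acid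
Conditions: LiOH, THF/MeOH/H2O, rt; then aq HCl to pH 4
Reagents that add atoms: lithium hydroxide, [Li+].[OH-]
Why: Ester saponification; the silyl ether and the alkene are stable to LiOH and to the mild acidification.

Step 8
Reactants: 11 tetrahydropyranylacetic acid
Product: 13 1-diazo-3-[(2S,3R,6S)-3-(tert-butyldimethylsilyloxy)-6-(prop-1-en-2-yl)oxan-2-yl]propan-2-one, via mixed anhydride 12 (not isolated)
Conditions: i-BuOCOCl, Et3N, THF, −15 °C; then CH2N2, Et2O, 0 °C → rt
Reagents that add atoms: isobutyl chloroformate, CC(C)COC(=O)Cl (carried in 12 only); diazomethane, [CH2-][N+]#N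
Why: Acylation of diazomethane by the mixed carbonic anhydride (first stage of the Arndt–Eistert sequence) gives the α-diazoketone under conditions that do not touch the ring stereocentres.

Step 9
Reactants: 13 diazoketone
Product: 15 (1S,2R,5Z,8S)-2-(tert-butyldimethylsilyloxy)-6-methyl-11-oxabicyclo[6.2.1]undec-5-en-9-one, via oxonium ylide 14 (not isolated)
Conditions: Cu(hfacac)2 (5 mol %), CH2Cl2, reflux
Reagents that add atoms: none
Why: Copper carbenoid formation, attack of the ring oxygen to give five-membered oxonium ylide 14 and its [2,3]-sigmatropic rearrangement through the isopropenyl group expand the tetrahydropyran by three atoms to the oxa-bridged oxonene, with C9 fixed cis to C2 by the bicyclic transition state and the Z-alkene expected as the main isomer under copper catalysis.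

Step 10
Reactants: 15 bicyclic ketone (C10 ketone)
Product: 16 (1S,2R,5Z,8S)-2-(tert-butyldimethylsilyloxy)-6-methyl-11-oxabicyclo[6.2.1]undeca-5,9-dien-9-yl triflate (C10 enol triflate; C1=C10)
Conditions: NaHMDS, THF, −78 °C; PhNTf2; aq NH4Cl
Reagents that add atoms: N-phenylbis(trifluoromethanesulfonimide), O=S(=O)(N(c1ccccc1)S(=O)(=O)C(F)(F)F)C(F)(F)F
Why: Kinetic deprotonation at the C1 methylene (enolisation toward the bridgehead C9 is strained) and O-sulfonylation of the enolate with PhNTf2 give the C10 enol triflate.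

Step 11
Reactants: 16 enol triflate silyl ether
Product: 17 (1S,2R,5Z,8S)-2-hydroxy-6-methyl-11-oxabicyclo[6.2.1]undeca-5,9-dien-9-yl triflate (free C3–OH)
Conditions: HF·pyridine, pyridine, THF, 0 °C → rt
Reagents that add atoms: none
Why: Fluoride cleavage of the secondary TBS ether under pyridine-buffered conditions to which the alkenyl triflate and the allylic ethers are inert.

Step 12
Reactants: 17 C3 alcohol
Product: 18 (1S,5Z,8S)-6-methyl-2-oxo-11-oxabicyclo[6.2.1]undeca-5,9-dien-9-yl triflate (C3 ketone)
Conditions: Dess–Martin periodinane, NaHCO3, CH2Cl2, 0 °C → rt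
Reagents that add atoms: none
Why: Dess–Martin oxidation is neutral and fast, so the doubly activated C2–H of the resulting β,γ-unsaturated α-alkoxy ketone is not enolised and the alkene does not migrate.

Step 13
Reactants: 18 C3 ketone
Product: 19 (1S,2S,5Z,8S)-2-hydroxy-2,6-dimethyl-11-oxabicyclo[6.2.1]undeca-5,9-dien-9-yl triflate (C3 tertiary carbinol)
Conditions: MeMgCl, CeCl3, THF, −78 °C
Reagents that add atoms: methylmagnesium chloride, C[Mg]Cl
Why: Organocerium 1,2-addition (weakly basic, so neither C2–H enolisation nor attack on the triflate is expected) with methyl delivered to the outer, peripheral face of the medium-ring ketone, which places the C3 oxygen on the side of the C1–C10 bridge as required for the later lactone.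

Step 14
Reactants: 19 C3 tertiary carbinol
Product: 20 (1S,2S,5Z,8S)-2,6-dimethyl-2-(triethylsilyloxy)-11-oxabicyclo[6.2.1]undeca-5,9-dien-9-yl triflate
Conditions: TESOTf, 2,6-lutidine, CH2Cl2, −78 → 0 °C
Reagents that add atoms: triethylsilyl triflate, CC[Si](CC)(CC)OS(=O)(=O)C(F)(F)F
Why: Silyl triflate silylation of the hindered tertiary carbinol; masking O3 prevents its transannular attack on the epoxide made in the next step.

Step 15
Reactants: 20 3-O-TES enol triflate
Product: 21 6,7-epoxide of 20 (6S,7R; oxirane oxygen on the ring face remote from the C1=C10 bridge)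
Conditions: m-CPBA, NaHCO3, CH2Cl2, 0 °C
Reagents that add atoms: m-chloroperbenzoic acid, OOC(=O)c1cccc(Cl)c1
Why: Prilezhaev epoxidation, chemoselective for the electron-rich trisubstituted C6=C7 over the electron-poor alkenyl triflate, on the outer face of the Z-oxonene (away from the C1=C10 bridge), which fixes the C7–O bond as in the target.

Step 16
Reactants: 21 epoxy enol triflate; 22 tributyl(1-ethoxyvinyl)stannane
Product: 23 C10-(1-ethoxyvinyl) diene epoxide (triflate of 21 replaced by C(OEt)=CH2)
Conditions: Pd(PPh3)4 (5 mol %), LiCl, THF, 65 °C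
Reagents that add atoms: none
Why: Stille coupling of the alkenyl triflate (chloride-assisted transmetallation) installs the 2-ethoxydiene; the epoxide and the silyl ether are inert to Pd(0) in the absence of acid.

Step 17
Reactants: 23 diene epoxide
Product: 24 (6R,7R)-6-methoxy-7-hydroxy diene (3-OTES; C10-(1-ethoxyvinyl))
Conditions: NaOMe, MeOH, 65 °C
Reagents that add atoms: sodium methoxide in methanol, C[O-].[Na+]
Why: Base-mediated SN2 opening of the trisubstituted epoxide at the secondary C6 with inversion gives the trans 6-OMe/7-OH pair (6R,7R), while enol ether, diene and tertiary TES ether are stable to methoxide.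

Step 18
Reactants: 24 methoxy alcohol diene
Product: 25 3,7-bis(triethylsilyl) ether of 24
Conditions: TESOTf, 2,6-lutidine, CH2Cl2, −78 → 0 °C
Reagents that add atoms: triethylsilyl triflate, CC[Si](CC)(CC)OS(=O)(=O)C(F)(F)F
Why: Lutidine-buffered silylation of the tertiary C7 carbinol (the acid-labile ethoxydiene survives) keeps O7 out of the enolate and acetylation steps that follow.

Step 19
Reactants: 25 bis-silylated diene; 26 methyl vinyl ketone
Product: 28 tricyclic methyl ketone (14-acetyl; C10=C11 ethyl enol ether; 6-OMe; 3,7-bis-OTES; H14 trans to H1), via C14-epimeric cycloadduct 27 (not isolated)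
Conditions: 26 (excess), toluene, 80 °C; then K2CO3, MeOH, rt
Reagents that add atoms: none
Why: Diels–Alder reaction whose "para" regiochemistry is set by the 2-ethoxy group (nucleophilic C12 to the enone β-carbon, C1 to the α-carbon) and whose facial selectivity follows from approach to C1 anti to the six-carbon bridge (H1 ends on the bridge face), after which carbonate equilibrates the enolisable C14 to the equatorial acetyl with H14 trans to H1.

Step 20
Reactants: 28 tricyclic methyl ketone
Product: 29 C15 enol triflate of 28 (C14–C(OTf)=CH2; C11 enol ether retained)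
Conditions: KHMDS, THF, −78 °C; PhNTf2; aq NH4Cl
Reagents that add atoms: N-phenylbis(trifluoromethanesulfonimide), O=S(=O)(N(c1ccccc1)S(=O)(=O)C(F)(F)F)C(F)(F)F
Why: Kinetic deprotonation of the methyl ketone at the unhindered CH3 rather than the tertiary C14–H and O-triflation of the potassium enolate give the 1,1-disubstituted alkenyl triflate, with no ester present to compete for the base and the C11 enol ether untouched.

Step 21
Reactants: 29 enol ether alkenyl triflate
Product: 30 C11 ketone (cis-fused; H10 syn to H1)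
Conditions: 0.1 M HCl, THF, 0 °C
Reagents that add atoms: water, O
Why: Mild acid hydrolysis of the tetrasubstituted enol ether gives the C11 ketone, and the epimerisable C10 settles (on protonation or by enol equilibration) in the more stable cis ring fusion with H10 syn to H1, while the alkenyl triflate and the tertiary TES ethers should survive brief dilute acid.

Step 22
Reactants: 30 C11 ketone
Product: 32 C11 tertiary acetate (11-Me; 11-OAc cis to C9), via bromomagnesium alkoxide 31 (not isolated)
Conditions: MeMgBr, THF, −78 → −20 °C; then Ac2O, DMAP (cat.), −20 °C → rt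
Reagents that add atoms: methylmagnesium bromide, C[Mg]Br; acetic anhydride, CC(=O)OC(C)=O
Why: Grignard 1,2-addition to the cyclohexanone from the axial direction, anti to the axial C10–C9 bond, gives the equatorial alkoxide (oxygen cis to C9, methyl cis to H10), which is acetylated in the same flask as its magnesium alkoxide, the classical way to esterify a tertiary carbinol; the alkenyl triflate is inert to the Grignard reagent at low temperature.

Step 23
Reactants: 32 bis-silylated acetate triflate
Product: 33 diol triflate: C15 alkenyl triflate with free C3–OH and C7–OH (key-step precursor)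
Conditions: HF·pyridine, pyridine, THF, 0 °C → rt
Reagents that add atoms: none
Why: Fluoride cleavage of both tertiary TES ethers under conditions to which the tertiary acetate, the alkenyl triflate and the methyl ether are inert.

Step 24
Reactants: 33 diol triflate; 34 carbon monoxide
Product: 35 15-methylene lactone (α-methylene seven-membered lactone; all other groups as in the target)
Conditions: Pd(PPh3)4 (10 mol %), CO (1 atm), i-Pr2NEt, DMAP (cat.), DMF, 70 °C, high dilution
Reagents that add atoms: none
Why: Pd(0) inserts into the C15–OTf bond, CO inserts to give the C16 acyl-palladium, and the C3 hydroxyl (directly or through the acyl-pyridinium formed with DMAP) attacks the acyl carbon, after which the amine base takes up triflic acid and Pd(0) is regenerated, so that C15–C16 and C16–O are formed in one operation. The closest known reaction type is the palladium-catalysed cyclocarbonylation of hydroxy alkenyl triflates and halides to α,β-unsaturated and α-methylene lactones. The seven-membered lactone closes by 7-exo-trig attack at the acyl carbon, and no stereocentre is formed (C15 stays sp2). The step needs chemoselectivity for O3 over O7 and over intermolecular capture: O7 could only give a bridged nine-membered ring, whereas the alkenyl arm on C14 and the C2–C3 arm on C1 are trans-diequatorial neighbours on the cyclohexane chair with the C3–O bond turned toward C14, and high dilution disfavours oligomers. The acyl-palladium (or acyl-pyridinium) is a stronger acylating agent than an activated acid, which offsets the low nucleophilicity of the tertiary carbinol, and the sp2 C15 removes one eclipsing interaction from the forming ring.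

Step 25
Reactants: 35 15-methylene lactone
Product: 36 target CNP0238771.1
Conditions: H2 (1 atm), 10% Pd/C, EtOAc, rt
Reagents that add atoms: none
Why: Heterogeneous syn-hydrogenation of the exocyclic methylene from its more open face, the side flanked only by the axial H14 (the sense seen with methylenecyclohexanes, where the new methyl ends up axial), should place H15 syn to H14 and so give (15R); acetate, ethers and lactone are inert.

**Compound list**

1 | methyl 4,4-dimethoxybutanoate | COC(=O)CCC(OC)OC | starting material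
2 | isopropenylmagnesium bromide | C=C(C)[Mg]Br | starting material
3 | 4,4-dimethoxy-N-methoxy-N-methylbutanamide (Weinreb amide) | CON(C)C(=O)CCC(OC)OC | intermediate
4 | 6,6-dimethoxy-2-methylhex-1-en-3-one | C=C(C)C(=O)CCC(OC)OC | intermediate
5 | (S)-6,6-dimethoxy-2-methylhex-1-en-3-ol | C=C(C)[C@@H](O)CCC(OC)OC | intermediate
6 | ethyl propiolate | C#CC(=O)OCC | starting material
7 | ethyl (E)-3-{[(3S)-6,6-dimethoxy-2-methylhex-1-en-3-yl]oxy}prop-2-enoate | C=C(C)[C@@H](O/C=C/C(=O)OCC)CCC(OC)OC | intermediate
8 | ethyl (E)-3-{[(3S)-2-methyl-6-oxohex-1-en-3-yl]oxy}prop-2-enoate | C=C(C)[C@@H](O/C=C/C(=O)OCC)CCC=O | intermediate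
9 | ethyl 2-[(2S,3R,6S)-3-hydroxy-6-(prop-1-en-2-yl)oxan-2-yl]acetate | CCOC(=O)C[C@@H]1O[C@H](C(C)=C)CC[C@H]1O | intermediate
10 | ethyl 2-[(2S,3R,6S)-3-(tert-butyldimethylsilyloxy)-6-(prop-1-en-2-yl)oxan-2-yl]acetate | CCOC(=O)C[C@@H]1O[C@H](C(C)=C)CC[C@H]1O[Si](C)(C)C(C)(C)C | intermediate
11 | 2-[(2S,3R,6S)-3-(tert-butyldimethylsilyloxy)-6-(prop-1-en-2-yl)oxan-2-yl]acetic acid | OC(=O)C[C@@H]1O[C@H](C(C)=C)CC[C@H]1O[Si](C)(C)C(C)(C)C | intermediate
12 | mixed isobutyl carbonic anhydride of 11 | CC(C)COC(=O)OC(=O)C[C@@H]1O[C@H](C(C)=C)CC[C@H]1O[Si](C)(C)C(C)(C)C | intermediate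
13 | 1-diazo-3-[(2S,3R,6S)-3-(tert-butyldimethylsilyloxy)-6-(prop-1-en-2-yl)oxan-2-yl]propan-2-one | [N-]=[N+]=CC(=O)C[C@@H]1O[C@H](C(C)=C)CC[C@H]1O[Si](C)(C)C(C)(C)C | intermediate
14 | bicyclic oxonium ylide (O bonded to C2, to the isopropenyl-bearing carbon and to the carbanionic C9) | C=C(C)[C@@H]1CC[C@@H](O[Si](C)(C)C(C)(C)C)[C@@H]2CC(=O)[CH-][O+]12 | intermediate
15 | (1S,2R,5Z,8S)-2-(tert-butyldimethylsilyloxy)-6-methyl-11-oxabicyclo[6.2.1]undec-5-en-9-one (C10 ketone, 3-OTBS, Z-C6=C7) | C/C1=C/CC[C@@H](O[Si](C)(C)C(C)(C)C)[C@@H]2CC(=O)[C@H](C1)O2 | intermediate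
16 | (1S,2R,5Z,8S)-2-(tert-butyldimethylsilyloxy)-6-methyl-11-oxabicyclo[6.2.1]undeca-5,9-dien-9-yl triflate | C/C1=C/CC[C@@H](O[Si](C)(C)C(C)(C)C)[C@@H]2C=C(OS(=O)(=O)C(F)(F)F)[C@H](C1)O2 | intermediate
17 | (1S,2R,5Z,8S)-2-hydroxy-6-methyl-11-oxabicyclo[6.2.1]undeca-5,9-dien-9-yl triflate | C/C1=C/CC[C@@H](O)[C@@H]2C=C(OS(=O)(=O)C(F)(F)F)[C@H](C1)O2 | intermediate
18 | (1S,5Z,8S)-6-methyl-2-oxo-11-oxabicyclo[6.2.1]undeca-5,9-dien-9-yl triflate | C/C1=C/CCC(=O)[C@@H]2C=C(OS(=O)(=O)C(F)(F)F)[C@H](C1)O2 | intermediate
19 | (1S,2S,5Z,8S)-2-hydroxy-2,6-dimethyl-11-oxabicyclo[6.2.1]undeca-5,9-dien-9-yl triflate | C/C1=C/CC[C@](C)(O)[C@@H]2C=C(OS(=O)(=O)C(F)(F)F)[C@H](C1)O2 | intermediate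
20 | (1S,2S,5Z,8S)-2,6-dimethyl-2-(triethylsilyloxy)-11-oxabicyclo[6.2.1]undeca-5,9-dien-9-yl triflate | C/C1=C/CC[C@](C)(O[Si](CC)(CC)CC)[C@@H]2C=C(OS(=O)(=O)C(F)(F)F)[C@H](C1)O2 | intermediate
21 | (6S,7R)-6,7-epoxide of 20 (oxirane on the face remote from the C1=C10 bridge) | C[C@]12O[C@H]1CC[C@](C)(O[Si](CC)(CC)CC)[C@@H]3C=C(OS(=O)(=O)C(F)(F)F)[C@H](C2)O3 | intermediate
22 | tributyl(1-ethoxyvinyl)stannane | CCCC[Sn](CCCC)(CCCC)C(=C)OCC | starting material
23 | C10-(1-ethoxyvinyl) diene epoxide | C[C@]12O[C@H]1CC[C@](C)(O[Si](CC)(CC)CC)[C@@H]3C=C(C(=C)OCC)[C@H](C2)O3 | intermediate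
24 | (6R,7R)-6-methoxy-7-hydroxy diene, 3-OTES | CO[C@@H]1CC[C@](C)(O[Si](CC)(CC)CC)[C@@H]2C=C(C(=C)OCC)[C@H](C[C@@]1(C)O)O2 | intermediate
25 | 3,7-bis(triethylsilyl) ether of 24 | CO[C@@H]1CC[C@](C)(O[Si](CC)(CC)CC)[C@@H]2C=C(C(=C)OCC)[C@H](C[C@@]1(C)O[Si](CC)(CC)CC)O2 | intermediate
26 | methyl vinyl ketone | CC(=O)C=C | starting material
27 | C14-epimeric cycloadduct (acetyl cis to the C1–C2 bond) | CO[C@@H]1CC[C@](C)(O[Si](CC)(CC)CC)[C@H]2O[C@@H](C[C@@]1(C)O[Si](CC)(CC)CC)C3=C(OCC)CC[C@H](C(C)=O)[C@H]23 | intermediate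
28 | tricyclic methyl ketone: 14-acetyl, C10=C11 ethyl enol ether, 6-OMe, 3,7-bis-OTES, H14 trans to H1 | CO[C@@H]1CC[C@](C)(O[Si](CC)(CC)CC)[C@H]2O[C@@H](C[C@@]1(C)O[Si](CC)(CC)CC)C3=C(OCC)CC[C@@H](C(C)=O)[C@H]23 | intermediate
29 | C15 enol triflate of 28 (C14–C(OTf)=CH2) | CO[C@@H]1CC[C@](C)(O[Si](CC)(CC)CC)[C@H]2O[C@@H](C[C@@]1(C)O[Si](CC)(CC)CC)C3=C(OCC)CC[C@@H](C(=C)OS(=O)(=O)C(F)(F)F)[C@H]23 | intermediate
30 | C11 ketone, cis-fused (H10 syn to H1) | CO[C@@H]1CC[C@](C)(O[Si](CC)(CC)CC)[C@H]2O[C@@H](C[C@@]1(C)O[Si](CC)(CC)CC)[C@@H]3C(=O)CC[C@@H](C(=C)OS(=O)(=O)C(F)(F)F)[C@H]23 | intermediate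
31 | bromomagnesium C11 alkoxide (11-Me, O cis to C9) | CO[C@@H]1CC[C@](C)(O[Si](CC)(CC)CC)[C@H]2O[C@@H](C[C@@]1(C)O[Si](CC)(CC)CC)[C@@H]3[C@](C)(O[Mg]Br)CC[C@@H](C(=C)OS(=O)(=O)C(F)(F)F)[C@H]23 | intermediate
32 | C11 tertiary acetate, 3,7-bis-OTES, C15 alkenyl triflate | CO[C@@H]1CC[C@](C)(O[Si](CC)(CC)CC)[C@H]2O[C@@H](C[C@@]1(C)O[Si](CC)(CC)CC)[C@@H]3[C@](C)(OC(C)=O)CC[C@@H](C(=C)OS(=O)(=O)C(F)(F)F)[C@H]23 | intermediate
33 | tricyclic C15 alkenyl triflate with free C3 and C7 carbinols (key-step precursor) | C=C(OS(=O)(=O)C(F)(F)F)[C@@H]1CC[C@@](C)(OC(C)=O)[C@@H]2[C@H]1[C@@H]3O[C@H]2C[C@@](C)(O)[C@H](OC)CC[C@]3(C)O | intermediate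
34 | carbon monoxide | [C-]#[O+] | starting material
35 | 15-methylene lactone | CO[C@@H]1CC[C@]2(C)OC(=O)C(=C)[C@@H]3CC[C@@](C)(OC(C)=O)[C@@H]4[C@H]3[C@@H]2O[C@H]4C[C@@]1(C)O | intermediate
36 | CNP0238771.1 | CO[C@@H]1CC[C@]2(C)OC(=O)[C@H](C)[C@@H]3CC[C@@](C)(OC(C)=O)[C@@H]4[C@H]3[C@@H]2O[C@H]4C[C@@]1(C)O | target

**Step count and risks**

Total step count: 25. Longest linear sequence: 25 steps (from 1; all other building blocks are commercial).

Step 24 (carbonylative lactonisation). Capture of the acyl-palladium by the hindered tertiary C3 hydroxyl may be too slow, so that decarbonylation and reduction of the alkenyl-palladium, hydrolysis by traces of water or intermolecular esterification take over. The fallback sets out from 33 and returns at 35. Hydroxycarbonylation of the triflate (Pd(OAc)2/dppf, CO, KOAc, wet DMSO) should give the 2-substituted acrylic acid F1. The C16–O bond is then closed on the C3 carbinol by Shiina lactonisation (2-methyl-6-nitrobenzoic anhydride, DMAP, Et3N, toluene, slow addition), so that the carbonyl is activated as an acyl-pyridinium instead of an acyl-metal.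

Step 17 (methoxide opening). SN2 attack at the neopentyl-like C6 from inside the medium ring may be sluggish, and base-induced elimination to an allylic alcohol or loss of the silyl ether on prolonged heating may compete. The fallback sets out from 20 and returns at 24, and replaces the substitution by an oxidation/reduction inversion. Dihydroxylation (OsO4 cat., NMO) on the outer face should give the 6,7-cis-diol F2. Dess–Martin oxidation of the secondary hydroxyl gives the 7-hydroxy-6-ketone F3. NaBH4, delivering hydride from the outer face, should give the 6,7-trans-diol F4. Selective methylation of the secondary hydroxyl (MeOTf, 2,6-di-tert-butyl-4-methylpyridine) gives the 6-O-methyl ether F5, and Stille coupling with 22 then gives 24.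

Step 25 (hydrogenation). Both faces of the exocyclic alkene carry only hydrogens nearby, so facial discrimination in the hydrogen delivery may be poor and the C15 epimer may form. The fallback sets out from 33 and returns at 36, and moves C15 under catalyst control before ring closure. The acrylic acid F1 (made as in the first fallback) is hydrogenated with Ru(OAc)2(BINAP)/H2, using the BINAP antipode that delivers (15R), to be identified by trial; this should give the (15R)-acid F6. Shiina lactonisation of F6 onto the C3 carbinol then gives 36.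

**Further compounds**

F1 | step 24 | 2-substituted acrylic acid (C16 acid on C15=CH2; free 3-OH and 7-OH; 11-OAc; 6-OMe) | C=C(C(=O)O)[C@@H]1CC[C@@](C)(OC(C)=O)[C@@H]2[C@H]1[C@@H]3O[C@H]2C[C@@](C)(O)[C@H](OC)CC[C@]3(C)O
F2 | step 17 | 6,7-cis-diol of 20 (both oxygens on the outer face) | O[C@H]1CC[C@](C)(O[Si](CC)(CC)CC)[C@@H]2C=C(OS(=O)(=O)C(F)(F)F)[C@H](C[C@@]1(C)O)O2
F3 | step 17 | 7-hydroxy-6-ketone | O=C1CC[C@](C)(O[Si](CC)(CC)CC)[C@@H]2C=C(OS(=O)(=O)C(F)(F)F)[C@H](C[C@@]1(C)O)O2
F4 | step 17 | (6R,7R)-6,7-trans-diol | O[C@@H]1CC[C@](C)(O[Si](CC)(CC)CC)[C@@H]2C=C(OS(=O)(=O)C(F)(F)F)[C@H](C[C@@]1(C)O)O2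
F5 | step 17 | (6R,7R)-6-methoxy-7-hydroxy enol triflate | CO[C@@H]1CC[C@](C)(O[Si](CC)(CC)CC)[C@@H]2C=C(OS(=O)(=O)C(F)(F)F)[C@H](C[C@@]1(C)O)O2
F6 | step 25 | (15R)-2-substituted propanoic acid (seco acid of the target) | C[C@@H](C(=O)O)[C@@H]1CC[C@@](C)(OC(C)=O)[C@@H]2[C@H]1[C@@H]3O[C@H]2C[C@@](C)(O)[C@H](OC)CC[C@]3(C)O
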